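**Strategy.** The butenolide (O1, C2=O, C3, C4, C5, exocyclic C6) is cut at C4–C5 and O1–C2. C4, the enoate β-carbon bearing ring A (4-hydroxyphenyl), and C5, the oxygenated carbon holding C6 and ring B (3-bromo-4-methoxyphenyl), are both innately electrophilic, so a carbene catalyst inverts the polarity of C4 within a ring A arylpropiolaldehyde. This carbon then attacks the ketone of a ring B arylpyruvate tert-butyl ester and the alkoxide lactonizes, creating both bonds and the ring in one operation. The C5 ester, which activates the ketone, is later expelled oxidatively as CO2 to unveil the Z-configured C5=C6 bond.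

Key step: step 7

Remark: the arylpyruvate ester is drawn as its keto tautomer, which is assumed to stay available by fast exchange with the Z-enol; ring A is carried as a triisopropylsilyl ether, which resists amidine base and trifluoroacetic acid better than smaller silyl ethers; the C5 ester is tert-butyl so that acid removes it without opening the lactone.

Step 1
Reactants: 1 4-iodophenol
Product: 2 (4-iodophenoxy)triisopropylsilane
Conditions: TIPSCl, imidazole, DMF, rt
Reagents that add atoms: chlorotriisopropylsilane (TIPSCl), CC(C)[Si](Cl)(C(C)C)C(C)C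
Why: Imidazole-promoted O-silylation of a phenol by a silyl chloride is routine, and the bulky triisopropylsilyl ether is chosen to withstand the acid, amidine base and oxidant met in steps 3, 7, 8 and 9.

Step 2
Reactants: 2 (4-iodophenoxy)triisopropylsilane; 3 3,3-diethoxyprop-1-yne
Product: 4 [4-(3,3-diethoxyprop-1-yn-1-yl)phenoxy]triisopropylsilane
Conditions: PdCl2(PPh3)2 (2 mol %), CuI (4 mol %), Et3N, THF, rt
Reagents that add atoms: none
Why: Sonogashira coupling of an aryl iodide with a terminal alkyne runs at rt under PdCl2(PPh3)2/CuI catalysis, conditions to which the diethyl acetal and the aryl silyl ether are inert.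

Step 3
Reactants: 4 [4-(3,3-diethoxyprop-1-yn-1-yl)phenoxy]triisopropylsilane
Product: 5 3-[4-(triisopropylsilyloxy)phenyl]prop-2-ynal
Conditions: TsOH·H2O (20 mol %), acetone/H2O (10:1), 40 °C
Reagents that add atoms: water, O
Why: Acid-catalysed acetal hydrolysis through the oxocarbenium ion releases the conjugated ynal, while the aryl triisopropylsilyl ether is stable to dilute aqueous acid.

Step 4
Reactants: 6 3-bromo-4-methoxybenzaldehyde; 7 N-acetylglycine
Product: 9 (Z)-4-(3-bromo-4-methoxybenzylidene)-2-methyloxazol-5(4H)-one, via 2-methyloxazol-5(4H)-one 8 (not isolated)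
Conditions: Ac2O, NaOAc, 110 °C
Reagents that add atoms: none
Why: Erlenmeyer–Plöchl azlactone synthesis, in which Ac2O cyclodehydrates 7 to oxazolone 8, whose acidic C4 methylene undergoes acetate-mediated Perkin-type condensation with aldehyde 6 to the thermodynamically preferred Z-arylidene azlactone, a geometry that is lost again in step 5.

Step 5
Reactants: 9 (Z)-4-(3-bromo-4-methoxybenzylidene)-2-methyloxazol-5(4H)-one
Product: 11 3-(3-bromo-4-methoxyphenyl)-2-oxopropanoic acid, via (Z)-2-acetamido-3-(3-bromo-4-methoxyphenyl)acrylic acid 10 (not isolated)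
Conditions: 3 M HCl aq/AcOH, reflux
Reagents that add atoms: water, O
Why: Aqueous acid opens the azlactone to dehydroamino acid 10 and then cleaves its enamide, the freed enamine tautomerizing to an imine that hydrolyses to the α-keto acid, which is the standard entry to arylpyruvic acids and leaves the aryl bromide and the methyl ether untouched.

Step 6
Reactants: 11 3-(3-bromo-4-methoxyphenyl)-2-oxopropanoic acid
Product: 12 tert-butyl 3-(3-bromo-4-methoxyphenyl)-2-oxopropanoate
Conditions: tert-butyl 2,2,2-trichloroacetimidate (2 equiv), CH2Cl2/cyclohexane, rt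
Reagents that add atoms: tert-butyl 2,2,2-trichloroacetimidate, CC(C)(C)OC(=N)C(Cl)(Cl)Cl
Why: The carboxylic acid protonates the trichloroacetimidate and is tert-butylated by collapse of the ion pair (imidate esterification), so no base or Lewis acid is present that could engage the enolizable ketone or its enol.

Step 7
Reactants: 5 3-[4-(triisopropylsilyloxy)phenyl]prop-2-ynal; 12 tert-butyl 3-(3-bromo-4-methoxyphenyl)-2-oxopropanoate
Product: 13 racemic tert-butyl 2-(3-bromo-4-methoxybenzyl)-3-[4-(triisopropylsilyloxy)phenyl]-5-oxo-2,5-dihydrofuran-2-carboxylate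
Conditions: 1,3-bis(2,6-diisopropylphenyl)imidazolium chloride (IPr·HCl, 15 mol %), DBU (15 mol %), LiCl (1.0 equiv), 4 Å MS, THF, rt, slow addition of 5 to 12 (1.5 equiv)
Reagents that add atoms: none
Why: The carbene adds to the aldehyde of 5 and proton transfer gives an alkynyl Breslow enol whose electron density is relayed through the triple bond to the ring A-bearing carbon (the future C4); this allenolate carbon attacks the lithium-chelated ketone of 12 (the future C5), the resulting allenol tautomerizes to an α,β-unsaturated acyl azolium, and the tertiary alkoxide acylates at C2 with release of the carbene. The closest known reaction type is the carbene/Lewis acid conjugate-umpolung (3+2) annulation of 3-arylpropiolaldehydes with α-keto esters and isatins to γ,γ-disubstituted butenolides, to which an enolizable arylpyruvate is a new member of the ketone class. The lactone ring closes by 5-exo-trig addition–elimination of the C5 alkoxide at the exocyclic acyl azolium carbonyl. The quaternary C5 centre forms as a racemate because catalyst and both partners are achiral, and no control is needed since C5 becomes sp2 in step 9. The step requires attack through the β-carbon and not the carbinol (acyl anion) carbon, which the two 2,6-diisopropylphenyl groups of the carbene shield while the aryl group on the alkyne terminus stabilizes the allenolate; it also requires ketone addition to outrun proton transfer from the CH2 of 12, which is favoured by the adjacent ester and lithium chelation raising ketone electrophilicity, by base held at the level of the azolium salt, and by slow addition of 5 to excess 12.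

Step 8
Reactants: 13 racemic tert-butyl 2-(3-bromo-4-methoxybenzyl)-3-[4-(triisopropylsilyloxy)phenyl]-5-oxo-2,5-dihydrofuran-2-carboxylate
Product: 14 racemic 2-(3-bromo-4-methoxybenzyl)-3-[4-(triisopropylsilyloxy)phenyl]-5-oxo-2,5-dihydrofuran-2-carboxylic acid
Conditions: TFA/CH2Cl2 (1:4), 0 °C to rt
Reagents that add atoms: none
Why: Acidolysis of the tert-butyl ester by E1 loss of the tert-butyl cation leaves the lactone, the aryl bromide, the methyl ether and the acid-resistant aryl triisopropylsilyl ether intact, and the acid is kept cold and used at once because a β,γ-unsaturated acid can lose CO2 on heating.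

Step 9
Reactants: 14 racemic 2-(3-bromo-4-methoxybenzyl)-3-[4-(triisopropylsilyloxy)phenyl]-5-oxo-2,5-dihydrofuran-2-carboxylic acid
Product: 15 (Z)-5-(3-bromo-4-methoxybenzylidene)-4-[4-(triisopropylsilyloxy)phenyl]furan-2(5H)-one
Conditions: Pb(OAc)4 (1.3 equiv), Cu(OAc)2 (10 mol %), pyridine, benzene, rt to 80 °C
Reagents that add atoms: none
Why: Kochi-type oxidative decarboxylation, in which the tetravalent lead carboxylate fragments with loss of CO2 to a C5 radical stabilized by O1 and the C3=C4 bond, divalent copper oxidizes it, and loss of a C6 proton (the only β-hydrogens) gives the conjugated ylidene, whose Z geometry, with ring B syn to O1 and remote from ring A on C4, should be favoured thermodynamically because the E isomer suffers allylic strain between the two aryl-bearing positions.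

Step 10
Reactants: 15 (Z)-5-(3-bromo-4-methoxybenzylidene)-4-[4-(triisopropylsilyloxy)phenyl]furan-2(5H)-one
Product: 16 (Z)-5-(3-bromo-4-methoxybenzylidene)-4-(4-hydroxyphenyl)furan-2(5H)-one
Conditions: TBAF (1.1 equiv), AcOH (1.2 equiv), THF, 0 °C
Reagents that add atoms: none
Why: Fluoride attacks silicon to cleave the aryl silyl ether (fluoride-mediated desilylation), and the acetic acid buffer protonates the phenoxide so that the enol lactone is not opened and the Z alkene is not isomerized.

**Compound list**

1 | 4-iodophenol | Oc1ccc(I)cc1 | starting material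
2 | (4-iodophenoxy)triisopropylsilane | CC(C)[Si](Oc1ccc(I)cc1)(C(C)C)C(C)C | intermediate
3 | 3,3-diethoxyprop-1-yne | CCOC(OCC)C#C | starting material
4 | [4-(3,3-diethoxyprop-1-yn-1-yl)phenoxy]triisopropylsilane | CCOC(OCC)C#Cc1ccc(O[Si](C(C)C)(C(C)C)C(C)C)cc1 | intermediate
5 | 3-[4-(triisopropylsilyloxy)phenyl]prop-2-ynal | O=CC#Cc1ccc(O[Si](C(C)C)(C(C)C)C(C)C)cc1 | intermediate
6 | 3-bromo-4-methoxybenzaldehyde | COc1ccc(C=O)cc1Br | starting material
7 | N-acetylglycine | CC(=O)NCC(=O)O | starting material
8 | 2-methyloxazol-5(4H)-one | CC1=NCC(=O)O1 | intermediate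
9 | (Z)-4-(3-bromo-4-methoxybenzylidene)-2-methyloxazol-5(4H)-one | CC1=N/C(=C\c2ccc(OC)c(Br)c2)C(=O)O1 | intermediate
10 | (Z)-2-acetamido-3-(3-bromo-4-methoxyphenyl)acrylic acid | CC(=O)N/C(=C\c1ccc(OC)c(Br)c1)C(=O)O | intermediate
11 | 3-(3-bromo-4-methoxyphenyl)-2-oxopropanoic acid | COc1ccc(CC(=O)C(=O)O)cc1Br | intermediate
12 | tert-butyl 3-(3-bromo-4-methoxyphenyl)-2-oxopropanoate | COc1ccc(CC(=O)C(=O)OC(C)(C)C)cc1Br | intermediate
13 | racemic tert-butyl 2-(3-bromo-4-methoxybenzyl)-3-[4-(triisopropylsilyloxy)phenyl]-5-oxo-2,5-dihydrofuran-2-carboxylate | COc1ccc(CC2(C(=O)OC(C)(C)C)OC(=O)C=C2c2ccc(O[Si](C(C)C)(C(C)C)C(C)C)cc2)cc1Br | intermediate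
14 | racemic 2-(3-bromo-4-methoxybenzyl)-3-[4-(triisopropylsilyloxy)phenyl]-5-oxo-2,5-dihydrofuran-2-carboxylic acid | COc1ccc(CC2(C(=O)O)OC(=O)C=C2c2ccc(O[Si](C(C)C)(C(C)C)C(C)C)cc2)cc1Br | intermediate
15 | (Z)-5-(3-bromo-4-methoxybenzylidene)-4-[4-(triisopropylsilyloxy)phenyl]furan-2(5H)-one | COc1ccc(/C=C2\OC(=O)C=C2c2ccc(O[Si](C(C)C)(C(C)C)C(C)C)cc2)cc1Br | intermediate
16 | (Z)-5-(3-bromo-4-methoxybenzylidene)-4-(4-hydroxyphenyl)furan-2(5H)-one | COc1ccc(/C=C2\OC(=O)C=C2c2ccc(O)cc2)cc1Br | target

**Step count.** Total: 10 steps. Longest linear sequence: 7 steps (steps 4, 5, 6, 7, 8, 9, 10; the ring A arm through steps 1, 2, 3, 7, 8, 9, 10 is equally long).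

**Steps most likely to fail**

1. Step 7. The acidic CH2 or enol of 12 may protonate the allenolate before carbon–carbon bond formation. The catalyst would then be diverted into acyl azolium chemistry (enol O-acylation, or Michael addition–lactonization to a dihydropyranone), or the enolate of 12 may add directly to the ynal. The fallback makes the C5=C6 bond by vinylogous aldol condensation and sets out from aldehyde 6. Suzuki–Miyaura coupling of purchased 4-bromofuran-2(5H)-one with (4-hydroxyphenyl)boronic acid (PdCl2(PPh3)2, KF, THF/H2O, 60 °C) should give 4-(4-hydroxyphenyl)furan-2(5H)-one F1. Silylation (TIPSCl, imidazole, DMF) should give 4-[4-(triisopropylsilyloxy)phenyl]furan-2(5H)-one F2. Treating F2 and 6 with TBSOTf and i-Pr2NEt in CH2Cl2 should generate tert-butyldimethyl({4-[4-(triisopropylsilyloxy)phenyl]furan-2-yl}oxy)silane F3 in the flask. F3 should add through C5 to the silyl-activated aldehyde (vinylogous Mukaiyama aldol) to give 5-[(3-bromo-4-methoxyphenyl)(tert-butyldimethylsilyloxy)methyl]-4-[4-(triisopropylsilyloxy)phenyl]furan-2(5H)-one F4. DBU added to the same flask should eliminate silanol (E1cB) to the Z-ylidene, so the fallback comes back to the route at 15, before step 10.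

2. Step 9. Non-oxidative loss of CO2 from the β,γ-unsaturated acid, dimerization of the stabilized C5 radical, or capture of the oxidized C5 centre by acetate in place of proton loss may compete, and the alkene geometry may not be set cleanly. The fallback sets out from 14 and separates decarboxylation from oxidation. Deliberate thermal decarboxylation (pyridine, 90 °C) should give racemic 5-(3-bromo-4-methoxybenzyl)-4-[4-(triisopropylsilyloxy)phenyl]furan-2(5H)-one F5. Wohl–Ziegler bromination (NBS, AIBN, PhCF3, 80 °C) at the allylic, oxygen-bearing C5–H should give racemic 5-bromo-5-(3-bromo-4-methoxybenzyl)-4-[4-(triisopropylsilyloxy)phenyl]furan-2(5H)-one F6. Dehydrobromination with Et3N (CH2Cl2, rt) should then give the conjugated Z-ylidene, coming back to the route at 15.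

3. Step 6. Esterification of the hindered, largely enolized keto acid may be slow, with competing enol O-alkylation or aldol self-condensation of 11. The fallback sets out from 11 and changes the ester and its mode of removal. Carboxylate alkylation with allyl bromide (KHCO3, DMF, rt) should give allyl 3-(3-bromo-4-methoxyphenyl)-2-oxopropanoate F7. F7 would be combined with 5 under the conditions of step 7 to give racemic allyl 2-(3-bromo-4-methoxybenzyl)-3-[4-(triisopropylsilyloxy)phenyl]-5-oxo-2,5-dihydrofuran-2-carboxylate F8. Tsuji–Trost deallylation (Pd(PPh3)4 cat., morpholine, THF, rt; the aryl bromide is inert to zerovalent palladium at rt) should free the acid, coming back to the route at 14 and making step 8 unnecessary.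

**Further compounds**

F1 | step 7 | 4-(4-hydroxyphenyl)furan-2(5H)-one | O=C1OCC(c2ccc(O)cc2)=C1
F2 | step 7 | 4-[4-(triisopropylsilyloxy)phenyl]furan-2(5H)-one | O=C1OCC(c2ccc(O[Si](C(C)C)(C(C)C)C(C)C)cc2)=C1
F3 | step 7 | tert-butyldimethyl({4-[4-(triisopropylsilyloxy)phenyl]furan-2-yl}oxy)silane | CC(C)(C)[Si](C)(C)Oc1cc(-c2ccc(O[Si](C(C)C)(C(C)C)C(C)C)cc2)co1
F4 | step 7 | 5-[(3-bromo-4-methoxyphenyl)(tert-butyldimethylsilyloxy)methyl]-4-[4-(triisopropylsilyloxy)phenyl]furan-2(5H)-one (racemic diastereomer mixture) | COc1ccc(C(O[Si](C)(C)C(C)(C)C)C2OC(=O)C=C2c2ccc(O[Si](C(C)C)(C(C)C)C(C)C)cc2)cc1Br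
F5 | step 9 | racemic 5-(3-bromo-4-methoxybenzyl)-4-[4-(triisopropylsilyloxy)phenyl]furan-2(5H)-one | COc1ccc(CC2OC(=O)C=C2c2ccc(O[Si](C(C)C)(C(C)C)C(C)C)cc2)cc1Br
F6 | step 9 | racemic 5-bromo-5-(3-bromo-4-methoxybenzyl)-4-[4-(triisopropylsilyloxy)phenyl]furan-2(5H)-one | COc1ccc(CC2(Br)OC(=O)C=C2c2ccc(O[Si](C(C)C)(C(C)C)C(C)C)cc2)cc1Br
F7 | step 6 | allyl 3-(3-bromo-4-methoxyphenyl)-2-oxopropanoate | COc1ccc(CC(=O)C(=O)OCC=C)cc1Br
F8 | step 6 | racemic allyl 2-(3-bromo-4-methoxybenzyl)-3-[4-(triisopropylsilyloxy)phenyl]-5-oxo-2,5-dihydrofuran-2-carboxylate | COc1ccc(CC2(C(=O)OCC=C)OC(=O)C=C2c2ccc(O[Si](C(C)C)(C(C)C)C(C)C)cc2)cc1Br
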